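**Plan**

- Retrosynthetic cuts: both prenyl C=C bonds (back to allyl groups); the C5–allyl and C7–allyl bonds (back to an aromatic 5-acyl-6-hydroxy-4-methoxy-7-methyl-2,3-dihydrobenzofuran); O1–C2; the aryl C5–acyl bond; the bond between ring carbon C2 and the side-chain carbinol carbon C2′; last C3a–C3.
- Forward order: the benzene ring is bought; the C3–C2 arm is attached (steps 1–4), the side chain is joined at C2–C2′ (step 6), the ketone is added (7), the dihydrofuran ring is closed at O1–C2 (9), the benzene ring is dearomatised by allylation at C7 and, after loss of the O4 methyl group, at C5 (10, 11), and cross-metathesis finishes (12).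
- Enabling feature: C2 (the ring CH bonded to O1) and C2′ (the exocyclic carbon bearing OH) are adjacent oxygen-bearing sp3 carbons, and C2′ carries a methyl and a 4-methylpent-3-enyl group that a face-selective addition to a ketone cannot tell apart. Each carbon is therefore drawn from an enantioenriched α-oxy organometallic and the two are joined by a stereospecific 1,2-boronate shift.
- Stereochemistry: C2′ from (R)-sulcatol (inverted in step 5, transferred with formal retention in step 6); C2 from copper-catalysed asymmetric aldehyde borylation (kept in step 6, inverted in step 9); C7 from the chiral palladium catalyst (step 10); C5 from the C7 centre (allyl enters anti to the C7 allyl group, step 11).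

Key step: step 6

Remark on labels: benzofuran numbering (O1, C2, C3, C3a, C4–C7, C7a); C2′ is the carbinol carbon of the side chain. Ar = 6-methoxy-3-methyl-2,4-bis{[2-(trimethylsilyl)ethoxy]methoxy}phenyl; SEM = [2-(trimethylsilyl)ethoxy]methyl; TES = triethylsilyl; Bneop = 5,5-dimethyl-1,3,2-dioxaborinan-2-yl.

Remark on assumptions: 5-methoxy-2-methylbenzene-1,3-diol and (R)-6-methylhept-5-en-2-ol are taken as catalogue compounds; for the chiral ligands of steps 4 and 10 one commercial antipode is written, and the antipode that gives the drawn configuration is to be fixed in the first run.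

**Step 1**
Reactants: 1 5-methoxy-2-methylbenzene-1,3-diol
Product: 2 5-methoxy-2-methyl-1,3-bis{[2-(trimethylsilyl)ethoxy]methoxy}benzene
Conditions: NaH, SEMCl, DMF, 0 °C → rt
Reagents that add atoms: 2-(trimethylsilyl)ethoxymethyl chloride, C[Si](C)(C)CCOCCl
Why: Williamson-type O-alkylation of both phenoxides should give acetal ethers that withstand organolithiums, direct ortho-lithiation and are later removed by fluoride.

**Step 2**
Reactants: 2 5-methoxy-2-methyl-1,3-bis{[2-(trimethylsilyl)ethoxy]methoxy}benzene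
Product: 4 2-Ar-ethan-1-ol, via aryllithium 3 (not isolated)
Conditions: nBuLi, TMEDA, THF, 0 °C; ethylene oxide, −78 °C → rt; H2O
Reagents that add atoms: ethylene oxide, C1CO1
Why: Directed ortho-metalation should take place at the ring CH flanked by OMe and OSEM (the two such positions are equivalent by symmetry), and the aryllithium opens ethylene oxide to the 2-arylethanol.

**Step 3**
Reactants: 4 2-Ar-ethan-1-ol
Product: 5 2-Ar-acetaldehyde
Conditions: Dess–Martin periodinane, CH2Cl2, 0 °C → rt
Reagents that add atoms: none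
Why: Dess–Martin oxidation should stop at the arylacetaldehyde under non-basic conditions that avoid enolisation.

**Step 4**
Reactants: 5 2-Ar-acetaldehyde
Product: 7 triethyl{[(1S)-2-Ar-1-(Bneop)ethyl]oxy}silane, via hydroxy boronate 6 (not isolated)
Conditions: CuCl (5 mol%), (R)-DTBM-SEGPHOS (5 mol%), KOtBu (10 mol%), bis(neopentyl glycolato)diboron, MeOH, THF, 30 °C; then TESCl, imidazole, 0 °C
Reagents that add atoms: bis(neopentyl glycolato)diboron, CC1(C)COB(OC1)B1OCC(C)(C)CO1; chlorotriethylsilane, CC[Si](Cl)(CC)CC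
Why: Copper(I)–boryl 1,2-addition to the aldehyde C=O (copper-catalysed enantioselective aldehyde borylation) with in situ O-silylation should give the α-silyloxy boronic ester, the chiral bisphosphine–copper complex choosing the aldehyde face to set the (S) centre that becomes C2; the neopentyl glycol diboron is used so that boron stays accessible in step 6.

**Step 5**
Reactants: 8 (2R)-6-methylhept-5-en-2-ol ((R)-sulcatol)
Product: 9 (2S)-6-methylhept-5-en-2-yl 2,4,6-tri(propan-2-yl)benzoate
Conditions: 2,4,6-triisopropylbenzoic acid, PPh3, DIAD, THF, 0 °C → rt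
Reagents that add atoms: 2,4,6-tri(propan-2-yl)benzoic acid, CC(C)c1cc(C(C)C)c(C(=O)O)c(C(C)C)c1
Why: Mitsunobu esterification of the secondary alcohol with the hindered acid proceeds by SN2 with inversion, which should turn (R)-8 into the (S)-ester whose carbinol carbon becomes C2′.

**Step 6**
Reactants: 9 (2S)-6-methylhept-5-en-2-yl 2,4,6-tri(propan-2-yl)benzoate; 7 triethyl{[(1S)-2-Ar-1-(Bneop)ethyl]oxy}silane
Product: 13 (2R,3S)-1-Ar-3,7-dimethyl-2-[(triethylsilyl)oxy]oct-6-en-3-ol, via lithiated benzoate 10 (not isolated), via boronate complex 11 (not isolated), via tertiary boronic ester 12 (not isolated)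
Conditions: sBuLi, TMEDA, cyclopentyl methyl ether, −60 °C; add 7, −60 °C → 45 °C; then NaOH, H2O2, THF/H2O, 0 °C
Reagents that add atoms: hydrogen peroxide, OO
Why: Proposed new method: sBuLi/TMEDA removes the carbinol hydrogen of 9 with retention to give the configurationally stable α-oxy organolithium 10, which adds to boron of 7 with retention (11); on warming, the 1-silyloxy-2-arylethyl group migrates from boron to carbon antiperiplanar to the departing triisopropylbenzoate (12), and C–B oxidation with retention gives 13, so the new C–C bond stands where the C–H bond of 9 stood. The closest known reaction type is the lithiation–borylation of secondary dialkyl triisopropylbenzoates with neopentyl glycol boronic esters to tertiary boronic esters, and α-alkoxyalkyl groups are known to migrate in Matteson homologation; the pairing with an α-silyloxy secondary boronic ester is the untested part. No ring is closed. The tertiary carbinol centre (S) comes stereospecifically from (S)-9 and the adjacent CH–O centre (R) from (S)-7, because the migrating carbon keeps its configuration and the carbenoid carbon is attacked only from the side opposite the leaving group. The step needs the 1,2-shift to outrun reversal of the crowded complex and β-elimination of the β-silyloxy boronate 12; the small neopentyl glycol ester, the small triethylsilyl group and oxidation at 0 °C are chosen to secure this.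

**Step 7**
Reactants: 13 (2R,3S)-1-Ar-3,7-dimethyl-2-[(triethylsilyl)oxy]oct-6-en-3-ol
Product: 15 1-{3-[(2R,3S)-3-hydroxy-3,7-dimethyl-2-(triethylsilyloxy)oct-6-en-1-yl]-2-methoxy-5-methyl-4,6-bis(SEM-oxy)phenyl}-2-methylpropan-1-one, via dilithio species 14 (not isolated)
Conditions: nBuLi (2.3 equiv), THF, −78 → 0 °C; iPrC(O)N(OMe)Me, −78 °C → rt
Reagents that add atoms: N-methoxy-N,2-dimethylpropanamide, CC(C)C(=O)N(C)OC
Why: After deprotonation of the tertiary alcohol, directed ortho-metalation at the only remaining ring CH (between OMe and OSEM) and acylation with the Weinreb amide should give the aryl ketone without over-addition; a silyl shift between the two side-chain oxygens would be harmless because both are freed in step 8.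

**Step 8**
Reactants: 15 1-{3-[(2R,3S)-3-hydroxy-3,7-dimethyl-2-(triethylsilyloxy)oct-6-en-1-yl]-2-methoxy-5-methyl-4,6-bis(SEM-oxy)phenyl}-2-methylpropan-1-one
Product: 16 1-{3-[(2R,3S)-2,3-dihydroxy-3,7-dimethyloct-6-en-1-yl]-4,6-dihydroxy-2-methoxy-5-methylphenyl}-2-methylpropan-1-one
Conditions: TBAF, THF, 60 °C
Reagents that add atoms: none
Why: Fluoride should cleave the triethylsilyl ether and, by β-elimination of the 2-(trimethylsilyl)ethyl groups, both SEM ethers, leaving the skeleton, the tertiary alcohol and the trisubstituted alkene untouched.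

**Step 9**
Reactants: 16 1-{3-[(2R,3S)-2,3-dihydroxy-3,7-dimethyloct-6-en-1-yl]-4,6-dihydroxy-2-methoxy-5-methylphenyl}-2-methylpropan-1-one
Product: 17 1-{(2S)-6-hydroxy-2-[(2S)-2-hydroxy-6-methylhept-5-en-2-yl]-4-methoxy-7-methyl-2,3-dihydro-1-benzofuran-5-yl}-2-methylpropan-1-one
Conditions: PPh3, DIAD, THF, 0 °C → rt
Reagents that add atoms: none
Why: Mitsunobu cycloetherification: the secondary alcohol is activated as its oxyphosphonium ion and displaced 5-exo-tet with inversion by the only phenol oxygen that can reach it (O7a, para to the ketone and not hydrogen-bonded), which converts the (R) carbinol into (S)-C2 and closes the dihydrofuran ring.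

**Step 10**
Reactants: 17 1-{(2S)-6-hydroxy-2-[(2S)-2-hydroxy-6-methylhept-5-en-2-yl]-4-methoxy-7-methyl-2,3-dihydro-1-benzofuran-5-yl}-2-methylpropan-1-one
Product: 18 (2S,7S)-2-[(2S)-2-hydroxy-6-methylhept-5-en-2-yl]-4-methoxy-7-methyl-5-(2-methylpropanoyl)-7-(prop-2-en-1-yl)-2,3-dihydro-1-benzofuran-6(7H)-one
Conditions: Pd2(dba)3 (2.5 mol%), (R,R)-DACH-phenyl Trost ligand (7.5 mol%), allyl methyl carbonate, toluene, 0 °C → rt
Reagents that add atoms: allyl methyl carbonate, C=CCOC(=O)OC
Why: Palladium-catalysed asymmetric allylic dearomatisation (Tsuji–Trost type) of the phenolate at the methyl-bearing ortho carbon C7 should give the 2,4-dienone, the acyl-bearing ortho carbon being deactivated and the para carbon C3a screened by the flanking OMe group, with the new quaternary centre set by the chiral ligand pocket.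

**Step 11**
Reactants: 18 (2S,7S)-2-[(2S)-2-hydroxy-6-methylhept-5-en-2-yl]-4-methoxy-7-methyl-5-(2-methylpropanoyl)-7-(prop-2-en-1-yl)-2,3-dihydro-1-benzofuran-6(7H)-one
Product: 20 (2S,5R,7S)-2-[(2S)-2-hydroxy-6-methylhept-5-en-2-yl]-7-methyl-5-(2-methylpropanoyl)-5,7-di(prop-2-en-1-yl)-2,3-dihydro-1-benzofuran-4,6(5H,7H)-dione, via lithium enolate 19 (not isolated)
Conditions: LiCl, DMF, 80 °C; then Pd(PPh3)4 (5 mol%), allyl methyl carbonate, rt
Reagents that add atoms: allyl methyl carbonate, C=CCOC(=O)OC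
Why: Chloride should remove the methyl group of the doubly activated vinylogous ester by SN2, and the triketone enolate is then C-allylated at C5 by the π-allylpalladium complex (Tsuji–Trost, O-allylation being reversible) on the face opposite the longer C7 substituent (allyl versus methyl), which gives the 5,7-trans-diallyl arrangement.

**Step 12**
Reactants: 20 (2S,5R,7S)-2-[(2S)-2-hydroxy-6-methylhept-5-en-2-yl]-7-methyl-5-(2-methylpropanoyl)-5,7-di(prop-2-en-1-yl)-2,3-dihydro-1-benzofuran-4,6(5H,7H)-dione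
Product: 21 (2S,5R,7S)-2-[(2S)-2-hydroxy-6-methylhept-5-en-2-yl]-7-methyl-5,7-bis(3-methylbut-2-en-1-yl)-5-(2-methylpropanoyl)-2,3-dihydro-1-benzofuran-4,6(5H,7H)-dione
Conditions: Grubbs II (10 mol%), 2-methylbut-2-ene, CH2Cl2, 40 °C
Reagents that add atoms: 2-methylbut-2-ene, CC=C(C)C
Why: Olefin cross-metathesis with excess 2-methylbut-2-ene should convert both monosubstituted allyl groups into prenyl groups with loss of propene, while the trisubstituted side-chain alkene can only exchange degenerately and no stereocentre is touched.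

**Compound list**

1 | 5-methoxy-2-methylbenzene-1,3-diol | COc1cc(O)c(C)c(O)c1 | starting material
2 | 5-methoxy-2-methyl-1,3-bis{[2-(trimethylsilyl)ethoxy]methoxy}benzene | COc1cc(OCOCC[Si](C)(C)C)c(C)c(OCOCC[Si](C)(C)C)c1 | intermediate
3 | Ar-lithium (aryllithium) | [Li]c1c(OC)cc(OCOCC[Si](C)(C)C)c(C)c1OCOCC[Si](C)(C)C | intermediate
4 | 2-Ar-ethan-1-ol | OCCc1c(OC)cc(OCOCC[Si](C)(C)C)c(C)c1OCOCC[Si](C)(C)C | intermediate
5 | 2-Ar-acetaldehyde | O=CCc1c(OC)cc(OCOCC[Si](C)(C)C)c(C)c1OCOCC[Si](C)(C)C | intermediate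
6 | (1S)-2-Ar-1-(Bneop)ethan-1-ol | O[C@H](Cc1c(OC)cc(OCOCC[Si](C)(C)C)c(C)c1OCOCC[Si](C)(C)C)B1OCC(C)(C)CO1 | intermediate
7 | triethyl{[(1S)-2-Ar-1-(Bneop)ethyl]oxy}silane | CC[Si](CC)(CC)O[C@H](Cc1c(OC)cc(OCOCC[Si](C)(C)C)c(C)c1OCOCC[Si](C)(C)C)B1OCC(C)(C)CO1 | intermediate
8 | (2R)-6-methylhept-5-en-2-ol | CC(C)=CCC[C@@H](C)O | starting material
9 | (2S)-6-methylhept-5-en-2-yl 2,4,6-tri(propan-2-yl)benzoate | CC(C)=CCC[C@H](C)OC(=O)c1c(C(C)C)cc(C(C)C)cc1C(C)C | intermediate
10 | (2S)-2-lithio-6-methylhept-5-en-2-yl 2,4,6-tri(propan-2-yl)benzoate | CC(C)=CCC[C@]([Li])(C)OC(=O)c1c(C(C)C)cc(C(C)C)cc1C(C)C | intermediate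
11 | lithium boronate complex of 10 and 7 (both carbon centres S) | [Li+].CC(C)=CCC[C@](C)(OC(=O)c1c(C(C)C)cc(C(C)C)cc1C(C)C)[B-]1(OCC(C)(C)CO1)[C@H](O[Si](CC)(CC)CC)Cc1c(OC)cc(OCOCC[Si](C)(C)C)c(C)c1OCOCC[Si](C)(C)C | intermediate
12 | 2-[(2R,3R)-1-Ar-3,7-dimethyl-2-(triethylsilyloxy)oct-6-en-3-yl]-5,5-dimethyl-1,3,2-dioxaborinane | CC(C)=CCC[C@](C)(B1OCC(C)(C)CO1)[C@H](O[Si](CC)(CC)CC)Cc1c(OC)cc(OCOCC[Si](C)(C)C)c(C)c1OCOCC[Si](C)(C)C | intermediate
13 | (2R,3S)-1-Ar-3,7-dimethyl-2-[(triethylsilyl)oxy]oct-6-en-3-ol | CC(C)=CCC[C@](C)(O)[C@H](O[Si](CC)(CC)CC)Cc1c(OC)cc(OCOCC[Si](C)(C)C)c(C)c1OCOCC[Si](C)(C)C | intermediate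
14 | dilithio species of 13 (lithium alkoxide, ring carbon between OMe and OSEM lithiated) | CC(C)=CCC[C@](C)(O[Li])[C@H](O[Si](CC)(CC)CC)Cc1c(OC)c([Li])c(OCOCC[Si](C)(C)C)c(C)c1OCOCC[Si](C)(C)C | intermediate
15 | 1-{3-[(2R,3S)-3-hydroxy-3,7-dimethyl-2-(triethylsilyloxy)oct-6-en-1-yl]-2-methoxy-5-methyl-4,6-bis(SEM-oxy)phenyl}-2-methylpropan-1-one | CC(C)=CCC[C@](C)(O)[C@H](O[Si](CC)(CC)CC)Cc1c(OC)c(C(=O)C(C)C)c(OCOCC[Si](C)(C)C)c(C)c1OCOCC[Si](C)(C)C | intermediate
16 | 1-{3-[(2R,3S)-2,3-dihydroxy-3,7-dimethyloct-6-en-1-yl]-4,6-dihydroxy-2-methoxy-5-methylphenyl}-2-methylpropan-1-one | CC(C)=CCC[C@](C)(O)[C@H](O)Cc1c(OC)c(C(=O)C(C)C)c(O)c(C)c1O | intermediate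
17 | 1-{(2S)-6-hydroxy-2-[(2S)-2-hydroxy-6-methylhept-5-en-2-yl]-4-methoxy-7-methyl-2,3-dihydro-1-benzofuran-5-yl}-2-methylpropan-1-one | CC(C)=CCC[C@](C)(O)[C@@H]1Cc2c(O1)c(C)c(O)c(C(=O)C(C)C)c2OC | intermediate
18 | (2S,7S)-2-[(2S)-2-hydroxy-6-methylhept-5-en-2-yl]-4-methoxy-7-methyl-5-(2-methylpropanoyl)-7-(prop-2-en-1-yl)-2,3-dihydro-1-benzofuran-6(7H)-one | CC(C)=CCC[C@](C)(O)[C@@H]1CC2=C(O1)[C@](C)(CC=C)C(=O)C(C(=O)C(C)C)=C2OC | intermediate
19 | lithium enolate of the 4-hydroxy analogue of 18 | [Li+].CC(C)=CCC[C@](C)(O)[C@@H]1CC2=C(O1)[C@](C)(CC=C)C(=O)C(C(=O)C(C)C)=C2[O-] | intermediate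
20 | (2S,5R,7S)-2-[(2S)-2-hydroxy-6-methylhept-5-en-2-yl]-7-methyl-5-(2-methylpropanoyl)-5,7-di(prop-2-en-1-yl)-2,3-dihydro-1-benzofuran-4,6(5H,7H)-dione | CC(C)=CCC[C@](C)(O)[C@@H]1CC2=C(O1)[C@](C)(CC=C)C(=O)[C@](CC=C)(C(=O)C(C)C)C2=O | intermediate
21 | (2S,5R,7S)-2-[(2S)-2-hydroxy-6-methylhept-5-en-2-yl]-7-methyl-5,7-bis(3-methylbut-2-en-1-yl)-5-(2-methylpropanoyl)-2,3-dihydro-1-benzofuran-4,6(5H,7H)-dione | CC(C)=CCC[C@](C)(O)[C@@H]1CC2=C(O1)[C@](C)(CC=C(C)C)C(=O)[C@](CC=C(C)C)(C(=O)C(C)C)C2=O | target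

**Step count**

Total: 12 steps. Longest linear sequence: 11 steps (1 → 21 through steps 1–4 and 6–12; step 5 prepares the second fragment).

**Steps most likely to fail**

Step 6 (Proposed new method). The crowded boronate complex may revert to its components, or the β-silyloxy boronate may lose the silyloxy group by β-elimination, before or instead of the 1,2-shift. The fallback uses known chemistry and brings the side chain in with the C2–C2′ bond already made; it sets out from 2 and comes back at 17. Nerol is epoxidised under Sharpless conditions (Ti(OiPr)4, D-(−)-diethyl tartrate, tBuOOH, −20 °C) to [(2R,3S)-3-methyl-3-(4-methylpent-3-en-1-yl)oxiran-2-yl]methanol F1, which is converted (Tf2O, 2,6-lutidine, −78 °C) into [(2R,3S)-3-methyl-3-(4-methylpent-3-en-1-yl)oxiran-2-yl]methyl trifluoromethanesulfonate F2. Aryllithium 3, made from 2 as in step 2, displaces the triflate at the CH2 carbon under CuBr·SMe2 catalysis to give (2R,3S)-2-(Ar-methyl)-3-methyl-3-(4-methylpent-3-en-1-yl)oxirane F3. Ortho-lithiation to the ring-lithiated epoxide F4 and acylation with the Weinreb amide as in step 7 give the aryl ketone epoxide F5. TBAF then frees both phenols, and the phenoxide next to the side chain opens the epoxide 5-exo at its CH carbon with inversion, which should give 17 directly.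

Step 10. Allylation may go to the ring-fusion carbon C3a or to oxygen instead of C7, or the ligand may fail to override the substrate in choosing the face of C7. The fallback exchanges the order of ring closure and dearomatisation; it sets out from 16 and comes back at 18. In 16, C7 is ortho to both free phenolic oxygens while C3a carries the branched diol chain, so allylation under the conditions of step 10 with one equivalent of carbonate, using whichever enantiomer of the ligand is found to set (S)-C7 in this substrate, should give (6S)-4-[(2R,3S)-2,3-dihydroxy-3,7-dimethyloct-6-en-1-yl]-5-hydroxy-3-methoxy-6-methyl-2-(2-methylpropanoyl)-6-(prop-2-en-1-yl)cyclohexa-2,4-dien-1-one F6. The Mitsunobu closure of step 9 is then applied to this vinylogous acid, whose enol oxygen at C7a displaces the activated secondary alcohol with inversion to give 18.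

Step 11. The enolate may be allylated on oxygen, or on the wrong face of C5 because methyl and allyl on C7 shield the two faces almost equally. The fallback separates C–O from C–C bond formation; it sets out from 18 and comes back at 20. Enolate 19, made as in step 11, is acidified to (2S,7S)-4-hydroxy-2-[(2S)-2-hydroxy-6-methylhept-5-en-2-yl]-7-methyl-5-(2-methylpropanoyl)-7-(prop-2-en-1-yl)-2,3-dihydro-1-benzofuran-6(7H)-one F7. This is O-allylated (allyl bromide, K2CO3, acetone) to (2S,7S)-2-[(2S)-2-hydroxy-6-methylhept-5-en-2-yl]-7-methyl-5-(2-methylpropanoyl)-7-(prop-2-en-1-yl)-4-(prop-2-en-1-yloxy)-2,3-dihydro-1-benzofuran-6(7H)-one F8. Heating in toluene (110 °C) should then move the allyl group from O4 to C5 by a [3,3] Claisen shift through a chair transition state on the face away from the C7 allyl group, giving 20.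

**Further compounds**

F1 | step 6 | [(2R,3S)-3-methyl-3-(4-methylpent-3-en-1-yl)oxiran-2-yl]methanol | CC(C)=CCC[C@]1(C)O[C@@H]1CO
F2 | step 6 | [(2R,3S)-3-methyl-3-(4-methylpent-3-en-1-yl)oxiran-2-yl]methyl trifluoromethanesulfonate | CC(C)=CCC[C@]1(C)O[C@@H]1COS(=O)(=O)C(F)(F)F
F3 | step 6 | (2R,3S)-2-(Ar-methyl)-3-methyl-3-(4-methylpent-3-en-1-yl)oxirane | CC(C)=CCC[C@]1(C)O[C@@H]1Cc1c(OC)cc(OCOCC[Si](C)(C)C)c(C)c1OCOCC[Si](C)(C)C
F4 | step 6 | ring-lithiated F3 (lithium between OMe and OSEM) | CC(C)=CCC[C@]1(C)O[C@@H]1Cc1c(OC)c([Li])c(OCOCC[Si](C)(C)C)c(C)c1OCOCC[Si](C)(C)C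
F5 | step 6 | 1-{2-methoxy-5-methyl-3-{[(2R,3S)-3-methyl-3-(4-methylpent-3-en-1-yl)oxiran-2-yl]methyl}-4,6-bis(SEM-oxy)phenyl}-2-methylpropan-1-one | CC(C)=CCC[C@]1(C)O[C@@H]1Cc1c(OC)c(C(=O)C(C)C)c(OCOCC[Si](C)(C)C)c(C)c1OCOCC[Si](C)(C)C
F6 | step 10 | (6S)-4-[(2R,3S)-2,3-dihydroxy-3,7-dimethyloct-6-en-1-yl]-5-hydroxy-3-methoxy-6-methyl-2-(2-methylpropanoyl)-6-(prop-2-en-1-yl)cyclohexa-2,4-dien-1-one | CC(C)=CCC[C@](C)(O)[C@H](O)CC1=C(O)[C@](C)(CC=C)C(=O)C(C(=O)C(C)C)=C1OC
F7 | step 11 | (2S,7S)-4-hydroxy-2-[(2S)-2-hydroxy-6-methylhept-5-en-2-yl]-7-methyl-5-(2-methylpropanoyl)-7-(prop-2-en-1-yl)-2,3-dihydro-1-benzofuran-6(7H)-one | CC(C)=CCC[C@](C)(O)[C@@H]1CC2=C(O1)[C@](C)(CC=C)C(=O)C(C(=O)C(C)C)=C2O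
F8 | step 11 | (2S,7S)-2-[(2S)-2-hydroxy-6-methylhept-5-en-2-yl]-7-methyl-5-(2-methylpropanoyl)-7-(prop-2-en-1-yl)-4-(prop-2-en-1-yloxy)-2,3-dihydro-1-benzofuran-6(7H)-one | CC(C)=CCC[C@](C)(O)[C@@H]1CC2=C(O1)[C@](C)(CC=C)C(=O)C(C(=O)C(C)C)=C2OCC=C
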